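**Retrosynthetic overview**
1. Last step: diimide saturation of a C≡C that links the dioxane to the cyclohexenone; the alkyne is kept until then because it steers the C3 configuration.
2. C3 and C2 (side chain): a propionate silyl ketene acetal adds to the cyclic peroxycarbenium ion of a 1,2-dioxan-3-yl acetate.
3. Key step: ring expansion of an enantioenriched cyclopropanecarbaldehyde with H2O2 (three- to six-membered ring; a C–C bond becomes C–O–O–C), which sets the tertiary peroxide centre C6 by inversion.
4. The cyclopropane comes from a C6 enynol (asymmetric Simmons–Smith) and is joined as its acetylide to a vinylogous ester made from cyclohexane-1,3-dione (Stork–Danheiser).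
5. Ring order: cyclohexenone (bought ring, refunctionalised), then cyclopropane, then 1,2-dioxane.

Assumption: the enynol used in step 4 is bought as the geometrically pure E isomer, and H2O2 is used as a dried ethereal solution.

**Route**

Step 1
Reactants: 1 cyclohexane-1,3-dione
Product: 2 2-methylcyclohexane-1,3-dione
Conditions: MeI, NaOH, H2O/dioxane, reflux
Reagents that add atoms: iodomethane (CI)
Why: C-alkylation of the stabilised 1,3-dione enolate installs the methyl group that ends up on the enone α-carbon; no stereocentre is formed.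

Step 2
Reactants: 2 2-methylcyclohexane-1,3-dione
Product: 3 2-methyl-3-(2-methylpropoxy)cyclohex-2-en-1-one
Conditions: i-BuOH, TsOH (cat.), toluene, reflux, Dean–Stark
Reagents that add atoms: 2-methylpropan-1-ol (CC(C)CO)
Why: acid-catalysed vinylogous ester formation with azeotropic removal of water masks one carbonyl for the later Stork–Danheiser transposition.

Step 3
Reactants: 3 2-methyl-3-(2-methylpropoxy)cyclohex-2-en-1-one
Product: 5 2,6,6-trimethyl-3-(2-methylpropoxy)cyclohex-2-en-1-one, via 2,6-dimethyl-3-(2-methylpropoxy)cyclohex-2-en-1-one 4 (not isolated)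
Conditions: LiN(i-Pr)2 (1.1 equiv), THF, −78 °C, MeI; then LiN(i-Pr)2 (1.2 equiv), −78 °C, MeI, → 0 °C
Reagents that add atoms: iodomethane (CI)
Why: kinetic deprotonation of a vinylogous ester occurs at the α' carbon (Stork–Danheiser alkylation), so two base/MeI cycles build the gem-dimethyl group next to the free carbonyl, and the racemic centre of 4 disappears in 5.

Step 4
Reactants: 6 (E)-3-methylpent-2-en-4-yn-1-ol
Product: 7 [(1S,2S)-2-ethynyl-2-methylcyclopropyl]methanol
Conditions: Et2Zn, CH2I2, DME, CH2Cl2, −10 °C (gives Zn(CH2I)2); then 6 and (4R,5R)-2-butyl-N,N,N',N'-tetramethyl-1,3,2-dioxaborolane-4,5-dicarboxamide (1.2 equiv), −10 °C → rt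
Reagents that add atoms: diiodomethane (ICI)
Why: Charette asymmetric Simmons–Smith cyclopropanation, in which the zinc alkoxide bound to the chiral dioxaborolane directs CH2 to one alkene face (the same face that gives the (1S,2S) product from (E)-cinnamyl alcohol with this ligand) and the E geometry is transferred stereospecifically, so the quaternary centre is set as (2S) with ethynyl trans to CH2OH.

Step 5
Reactants: 7 [(1S,2S)-2-ethynyl-2-methylcyclopropyl]methanol; 5 2,6,6-trimethyl-3-(2-methylpropoxy)cyclohex-2-en-1-one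
Product: 9 3-{[(1S,2S)-2-(hydroxymethyl)-1-methylcyclopropyl]ethynyl}-2,4,4-trimethylcyclohex-2-en-1-one, via dilithium alkoxide of the 1,2-adduct 8 (not isolated)
Conditions: 7, n-BuLi (2.2 equiv), THF, −78 → 0 °C; 5, −78 °C → rt; then 1 M HCl, rt
Reagents that add atoms: water (O), which supplies the carbonyl oxygen by exchange; the net balance is unchanged
Why: Stork–Danheiser sequence, in which the acetylide end of the dianion adds 1,2 to the vinylogous ester and acid hydrolysis with loss of the tertiary hydroxyl transposes the carbonyl to give the 3-alkynyl enone, leaving the cyclopropane stereocentres untouched.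

Step 6
Reactants: 9 3-{[(1S,2S)-2-(hydroxymethyl)-1-methylcyclopropyl]ethynyl}-2,4,4-trimethylcyclohex-2-en-1-one
Product: 10 (1S,2S)-2-methyl-2-[(2,6,6-trimethyl-3-oxocyclohex-1-en-1-yl)ethynyl]cyclopropane-1-carbaldehyde
Conditions: TEMPO (cat.), PhI(OAc)2, CH2Cl2, rt
Reagents that add atoms: none
Why: oxoammonium-mediated (TEMPO) oxidation takes the primary alcohol to the aldehyde without over-oxidation and leaves the enone, the alkyne and the quaternary centre alone.

Step 7
Reactants: 10 (1S,2S)-2-methyl-2-[(2,6,6-trimethyl-3-oxocyclohex-1-en-1-yl)ethynyl]cyclopropane-1-carbaldehyde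
Product: 12 (6S)-6-methyl-6-[(2,6,6-trimethyl-3-oxocyclohex-1-en-1-yl)ethynyl]-1,2-dioxan-3-ol, via γ-hydroperoxy aldehyde 11 (not isolated)
Conditions: H2O2 (anhydrous, in Et2O, 5 equiv), Sc(OTf)3 (10 mol%), CH2Cl2, −40 → 0 °C
Reagents that add atoms: hydrogen peroxide (OO)
Why: Proposed new method: perhydrolytic ring expansion of a cyclopropanecarbaldehyde, in which Sc(OTf)3 activates the formyl group so that the C1–C2 bond acts as a homo-Michael acceptor, H2O2 attacks the quaternary propargylic C2 from the side opposite C1 (SN2-like, inversion; the slim alkynyl group leaves the backside open and the electron-poor ynone disfavours a free cation that would racemise), and the resulting enol tautomerises to 11, which closes to the peroxyhemiacetal, so the (2S) centre of 10 becomes the tertiary peroxide centre C6; the closest known reaction types are the Lewis-acid-promoted stereoinvertive opening of cyclopropyl ketones at a quaternary carbon by halide or azide, the Lewis-acid perhydrolysis of 2,2-disubstituted oxetanes with inversion, the Cloke–Wilson ring expansion and the aerobic cobalt-catalysed ring expansion of cyclobutanols to 1,2-dioxan-3-ols.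

Step 8
Reactants: 12 (6S)-6-methyl-6-[(2,6,6-trimethyl-3-oxocyclohex-1-en-1-yl)ethynyl]-1,2-dioxan-3-ol
Product: 13 (6S)-6-methyl-6-[(2,6,6-trimethyl-3-oxocyclohex-1-en-1-yl)ethynyl]-1,2-dioxan-3-yl acetate
Conditions: Ac2O, Et3N, DMAP (cat.), CH2Cl2, 0 °C
Reagents that add atoms: acetic anhydride (CC(=O)OC(C)=O)
Why: acylation of the peroxyhemiacetal hydroxyl gives the anomeric acetate as leaving group for peroxycarbenium formation, and the two C3 epimers converge in step 10.

Step 9
Reactants: 14 methyl propanoate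
Product: 15 (Z)-tert-butyl[(1-methoxyprop-1-en-1-yl)oxy]dimethylsilane
Conditions: LiN(i-Pr)2, THF/DMPU, −78 °C; TBSCl, −78 °C → rt
Reagents that add atoms: tert-butyldimethylsilyl chloride (CC(C)(C)[Si](C)(C)Cl)
Why: Ireland-type enolisation in the presence of DMPU gives the enolate with OLi cis to methyl, which is trapped on oxygen as the (Z)-silyl ketene acetal needed for syn selectivity in step 10.

Step 10
Reactants: 13 (6S)-6-methyl-6-[(2,6,6-trimethyl-3-oxocyclohex-1-en-1-yl)ethynyl]-1,2-dioxan-3-yl acetate; 15 (Z)-tert-butyl[(1-methoxyprop-1-en-1-yl)oxy]dimethylsilane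
Product: 17 methyl (2R)-2-{(3S,6S)-6-methyl-6-[(2,6,6-trimethyl-3-oxocyclohex-1-en-1-yl)ethynyl]-1,2-dioxan-3-yl}propanoate, via 1,2-dioxan-3-ylium ion 16 (not isolated)
Conditions: TMSOTf (0.3 equiv), CH2Cl2, −78 °C
Reagents that add atoms: none
Why: Mukaiyama-type alkylation of a peroxycarbenium ion, in which axial attack on the half-chair ion with the slim alkynyl group pseudoaxial and methyl pseudoequatorial (A values about 0.4 against 1.7 kcal/mol) places the new bond cis to the C6 methyl group (3S), and the (Z)-ketene acetal reacts through the open antiperiplanar transition state (ring over the C–H side of the nucleophile, small OMe next to the ring CH2) to give the 2,3-syn (2R) ester, with minor diastereomers removed by chromatography.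

Step 11
Reactants: 17 methyl (2R)-2-{(3S,6S)-6-methyl-6-[(2,6,6-trimethyl-3-oxocyclohex-1-en-1-yl)ethynyl]-1,2-dioxan-3-yl}propanoate
Product: 19 methyl (2R)-2-{(3S,6R)-6-methyl-6-[2-(2,6,6-trimethyl-3-oxocyclohex-1-en-1-yl)ethyl]-1,2-dioxan-3-yl}propanoate (methyl diacarnoate A), via (Z)-alkene 18 (not isolated)
Conditions: KO2CN=NCO2K (excess), AcOH, MeOH, 0 °C → rt, repeated until 18 is consumed
Reagents that add atoms: none
Why: diimide transfers hydrogen in a concerted syn fashion to the alkyne and then to the alkene but does not touch the O–O bond, the ester or the tetrasubstituted enone, so the three stereocentres are unchanged (C6 becomes R only because the CIP priorities change).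

**Compound list**
1 | cyclohexane-1,3-dione | O=C1CCCC(=O)C1 | starting material
2 | 2-methylcyclohexane-1,3-dione | CC1C(=O)CCCC1=O | intermediate
3 | 2-methyl-3-(2-methylpropoxy)cyclohex-2-en-1-one | CC1=C(OCC(C)C)CCCC1=O | intermediate
4 | 2,6-dimethyl-3-(2-methylpropoxy)cyclohex-2-en-1-one (racemic, not isolated) | CC1=C(OCC(C)C)CCC(C)C1=O | intermediate
5 | 2,6,6-trimethyl-3-(2-methylpropoxy)cyclohex-2-en-1-one | CC1=C(OCC(C)C)CCC(C)(C)C1=O | intermediate
6 | (E)-3-methylpent-2-en-4-yn-1-ol | OC/C=C(\C)C#C | starting material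
7 | [(1S,2S)-2-ethynyl-2-methylcyclopropyl]methanol | OC[C@H]1C[C@]1(C)C#C | intermediate
8 | 1-{[(1S,2S)-2-(hydroxymethyl)-1-methylcyclopropyl]ethynyl}-2,6,6-trimethyl-3-(2-methylpropoxy)cyclohex-2-en-1-ol (formed as its dilithium alkoxide, both C1 epimers, not isolated) | OC[C@H]1C[C@]1(C)C#CC2(O)C(C)=C(OCC(C)C)CCC2(C)C | intermediate
9 | 3-{[(1S,2S)-2-(hydroxymethyl)-1-methylcyclopropyl]ethynyl}-2,4,4-trimethylcyclohex-2-en-1-one | OC[C@H]1C[C@]1(C)C#CC2=C(C)C(=O)CCC2(C)C | intermediate
10 | (1S,2S)-2-methyl-2-[(2,6,6-trimethyl-3-oxocyclohex-1-en-1-yl)ethynyl]cyclopropane-1-carbaldehyde | O=C[C@H]1C[C@]1(C)C#CC2=C(C)C(=O)CCC2(C)C | intermediate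
11 | (4S)-4-hydroperoxy-4-methyl-6-(2,6,6-trimethyl-3-oxocyclohex-1-en-1-yl)hex-5-ynal (not isolated) | O=CCC[C@@](C)(C#CC1=C(C)C(=O)CCC1(C)C)OO | intermediate
12 | (6S)-6-methyl-6-[(2,6,6-trimethyl-3-oxocyclohex-1-en-1-yl)ethynyl]-1,2-dioxan-3-ol (both C3 epimers) | OC1CC[C@@](C)(C#CC2=C(C)C(=O)CCC2(C)C)OO1 | intermediate
13 | (6S)-6-methyl-6-[(2,6,6-trimethyl-3-oxocyclohex-1-en-1-yl)ethynyl]-1,2-dioxan-3-yl acetate (both C3 epimers) | CC(=O)OC1CC[C@@](C)(C#CC2=C(C)C(=O)CCC2(C)C)OO1 | intermediate
14 | methyl propanoate | CCC(=O)OC | starting material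
15 | (Z)-tert-butyl[(1-methoxyprop-1-en-1-yl)oxy]dimethylsilane | C/C=C(\O[Si](C)(C)C(C)(C)C)OC | intermediate
16 | (6S)-6-methyl-6-[(2,6,6-trimethyl-3-oxocyclohex-1-en-1-yl)ethynyl]-1,2-dioxan-3-ylium (peroxycarbenium ion, not isolated) | C1CC[C@@](C)(C#CC2=C(C)C(=O)CCC2(C)C)O[O+]=1 | intermediate
17 | methyl (2R)-2-{(3S,6S)-6-methyl-6-[(2,6,6-trimethyl-3-oxocyclohex-1-en-1-yl)ethynyl]-1,2-dioxan-3-yl}propanoate | COC(=O)[C@H](C)[C@@H]1CC[C@@](C)(C#CC2=C(C)C(=O)CCC2(C)C)OO1 | intermediate
18 | methyl (2R)-2-{(3S,6S)-6-methyl-6-[(Z)-2-(2,6,6-trimethyl-3-oxocyclohex-1-en-1-yl)ethenyl]-1,2-dioxan-3-yl}propanoate (not isolated) | COC(=O)[C@H](C)[C@@H]1CC[C@@](C)(/C=C\C2=C(C)C(=O)CCC2(C)C)OO1 | intermediate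
19 | methyl (2R)-2-{(3S,6R)-6-methyl-6-[2-(2,6,6-trimethyl-3-oxocyclohex-1-en-1-yl)ethyl]-1,2-dioxan-3-yl}propanoate (methyl diacarnoate A) | COC(=O)[C@H](C)[C@@H]1CC[C@@](C)(CCC2=C(C)C(=O)CCC2(C)C)OO1 | target

**Step count and risks**

Total steps: 11. Longest linear sequence: 9 (steps 1, 2, 3, 5, 6, 7, 8, 10, 11).

The three steps most likely to fail:

Step 5. The acetylide must add to a carbonyl that is both hindered (flanked by a quaternary carbon) and deactivated as a vinylogous ester. The fallback sets out from 3 and 7 and comes back at 10, bypassing 9. Reduce 3 with LiAlH4 and hydrolyse with dilute HCl to 2-methylcyclohex-2-en-1-one F1. Methylate F1 twice at C6 (LiN(i-Pr)2, MeI) to 2,6,6-trimethylcyclohex-2-en-1-one F2. Add the dilithio derivative of 7 (with CeCl3) to this more electrophilic ketone to give 1-{[(1S,2S)-2-(hydroxymethyl)-1-methylcyclopropyl]ethynyl}-2,6,6-trimethylcyclohex-2-en-1-ol F3. Treat F3 with pyridinium chlorochromate, [C5H5NH][CrO3Cl], in CH2Cl2; this effects the oxidative 1,3-transposition of the tertiary allylic alcohol (Dauben–Babler) and oxidises the primary alcohol in the same flask, giving 10.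

Step 7 (the proposed new step). H2O2 may only add reversibly to the formyl group, may oxidise it, may attack the ring CH2 instead of the quaternary carbon, or the carbonyl oxygen may close to a dihydrofuran. The fallback uses known chemistry, sets out from 10 and comes back at 12. Open the cyclopropane first with bromide (Me3SiBr, CH2Cl2, −78 °C, aqueous work-up), a known ring opening of cyclopropyl carbonyl compounds that proceeds with inversion at a quaternary carbon, to give (4S)-4-bromo-4-methyl-6-(2,6,6-trimethyl-3-oxocyclohex-1-en-1-yl)hex-5-ynal F4. Exchange the tertiary bromide for OOH by silver-assisted perhydrolysis (AgOCOCF3, H2O2, Et2O, 0 °C); the hydroperoxy aldehyde 11 so formed closes to 12. Because the silver step runs through an ion pair, the configuration at C6 is not secured; 12 would then be resolved as its acetate 13 by preparative chromatography on a chiral phase.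

Step 10. Two stereocentres come from one bond formation. The facial bias from C6 and the syn preference are each expected to be only moderate (roughly 5:1 or better each, estimated from the A-value difference and the transition-state model, not from a measured case), and the Lewis acid could ionise the peroxide. The fallback sets out from 13 and comes back at 17. Replace the ester enolate equivalent by an allylsilane, the nucleophile class best documented for peroxycarbenium ions: Hosomi–Sakurai reaction of 13 with (Z)-but-2-enyl(trimethyl)silane (SnCl4 or TMSOTf, CH2Cl2, −78 °C). On the same open transition-state model this should again give syn, namely (3S,6S)-3-[(2S)-but-3-en-2-yl]-6-methyl-6-[(2,6,6-trimethyl-3-oxocyclohex-1-en-1-yl)ethynyl]-1,2-dioxane F5. Cleave the vinyl group selectively by ozonolysis (O3, CH2Cl2, −78 °C, then Me2S) to (2R)-2-{(3S,6S)-6-methyl-6-[(2,6,6-trimethyl-3-oxocyclohex-1-en-1-yl)ethynyl]-1,2-dioxan-3-yl}propanal F6. Oxidise (NaClO2, NaH2PO4, 2-methylbut-2-ene) to (2R)-2-{(3S,6S)-6-methyl-6-[(2,6,6-trimethyl-3-oxocyclohex-1-en-1-yl)ethynyl]-1,2-dioxan-3-yl}propanoic acid F7 and esterify (Me3SiCHN2, MeOH) to 17. Diastereomers are separated at F5 or 17.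

**Further compounds**
F1 | step 5 | 2-methylcyclohex-2-en-1-one | CC1=CCCCC1=O
F2 | step 5 | 2,6,6-trimethylcyclohex-2-en-1-one | CC1=CCCC(C)(C)C1=O
F3 | step 5 | 1-{[(1S,2S)-2-(hydroxymethyl)-1-methylcyclopropyl]ethynyl}-2,6,6-trimethylcyclohex-2-en-1-ol | OC[C@H]1C[C@]1(C)C#CC2(O)C(C)=CCCC2(C)C
F4 | step 7 | (4S)-4-bromo-4-methyl-6-(2,6,6-trimethyl-3-oxocyclohex-1-en-1-yl)hex-5-ynal | O=CCC[C@@](C)(C#CC1=C(C)C(=O)CCC1(C)C)Br
F5 | step 10 | (3S,6S)-3-[(2S)-but-3-en-2-yl]-6-methyl-6-[(2,6,6-trimethyl-3-oxocyclohex-1-en-1-yl)ethynyl]-1,2-dioxane | C=C[C@H](C)[C@@H]1CC[C@@](C)(C#CC2=C(C)C(=O)CCC2(C)C)OO1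
F6 | step 10 | (2R)-2-{(3S,6S)-6-methyl-6-[(2,6,6-trimethyl-3-oxocyclohex-1-en-1-yl)ethynyl]-1,2-dioxan-3-yl}propanal | O=C[C@H](C)[C@@H]1CC[C@@](C)(C#CC2=C(C)C(=O)CCC2(C)C)OO1
F7 | step 10 | (2R)-2-{(3S,6S)-6-methyl-6-[(2,6,6-trimethyl-3-oxocyclohex-1-en-1-yl)ethynyl]-1,2-dioxan-3-yl}propanoic acid | OC(=O)[C@H](C)[C@@H]1CC[C@@](C)(C#CC2=C(C)C(=O)CCC2(C)C)OO1
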